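The chemist following the dusk flask reads just two columns, solid substrate and single product, and you must reach 40 h from them.

all flasks: solid substrate 0.15 M

| charge | reagent | scavenger | remark | time |
|---|---|---|---|---|
| dusk | 0.18 M | 0.075 M | the very flask that is asked about, followed so far |  |
| flask | 0.180 M | 0.0750 M |  | 40 h |

- dusk (time / h: solid substrate / %, single product / %): 1.00: 99.3, 0.1; 1.33: 98.8, 0.5; 2.00: 98.6, 0; 3.00: 98.1, 0.2; 5.00: 95.8, 0.7; 8.00: 93.7, 1.9; 12.0: 90.7, 2.8

(readings scatter by 0.3 percentage points)

- at the start none of the solid substrate is in solution
- a reading or a percentage of double product counts all its forms, free or not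

- the solid substrate standing at 40 h, as a percentage of the solid substrate charged (only what is still solid)
- the single product standing at 40 h, as a percentage of the solid substrate charged
- the double product standing at 40 h, as a percentage of the solid substrate charged
- the triple product standing at 40 h, as a percentage of the solid substrate charged

The solid falls nearly in a line, so take a feed f = 0.00775 h⁻¹ of the charge from the last reading. But single product there is 2.8% against 9.30% lost, so a dissolved pool P stands between them. From 5.00 h to 12.0 h single product gains 0.00300 h⁻¹ of the charge while P reads 4.40% at 8.00 h, so κ = 0.0682 h⁻¹, the fraction of P converted per hour, a pseudo-first-order constant, read through a scatter of 0.3 percentage points.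

Early, P grows as f·t; late, it levels at f/κ. Joined, with x = κt, P = (f/κ)(1 − e^−x), and the ratio R of single product to P is x/(1 − e^−x) − 1, free of f. At 40 h, x = 2.73, so I reckon solid 69.0%, P 10.6%, conversion 20.4% and R 1.92; double and triple product were not read, so the readings are silent on them, and booking the conversion as single product is my assumption.

The forecast says “Most of the loss therefore sits as dissolved substrate” and gives solid 69%, single 14%, double 4.5% and triple 0.7%, its single product below my figure.

The flask holds solid substrate 73.3%, single product 15.9%, double product 0.245%, triple product 0.225% and starting material, your P, 9.85%.

    starting material + reagent → single product + released group (k = 0.350 M⁻¹ h⁻¹)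
    reagent + single product → double product + released group (k = 0.0110 M⁻¹ h⁻¹)
    reagent + double product → triple product + released group (k = 0.430 M⁻¹ h⁻¹)
    reagent + triple product → tetra adduct + released group (k = 0.0130 M⁻¹ h⁻¹)
    crystals ⇌ double product, rate k5*(cs5 - [double product]) while solid is left; crystals form when [double product] > cs5 (solubility = 0.0570 M, k = 8.50 h⁻¹)
    starting material + released group ⇌ idle adduct, settled at all times (K = 22.0 M⁻¹)
    scavenger + released group → scavenged by-product (k = 7.30 M⁻¹ h⁻¹)
    solid substrate ⇌ starting material, rate k8*(cs8 - [starting material]) while solid is left; crystals form when [starting material] > cs8 (solubility = 0.0560 M, k = 0.0220 h⁻¹)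

At 18.6 h this flask's reagent went 45 times as fast into single product as into double product, and nearly all of the converted material stands as single product. The feed averaged 0.00668 h⁻¹ against f, yet R, free of f, reads 1.61 against my 1.92; for the neighbouring flask with 0.072 M of reagent, κ scaled by the reagent gives x = 1.09 and R = 0.643, and that flask holds 0.571.

Readings and results come from a simulation with made-up constants; the scatter is artificial.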